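**Retrosynthetic overview**
- Plakortolide S ⇐ aryl silyl ether cleavage ⇐ cis-fused 1,2-dioxane closed last by a 6-exo peroxy-oxa-Michael addition (C3–O bond) of a C6 hydroperoxide onto a preformed butenolide.
- C6 hydroperoxide ⇐ catalyst-controlled Markovnikov addition of H2O2 (C6–O bond) to the 1,1-disubstituted alkene of the butenolide (the proposed new step).
- Butenolide (first ring) ⇐ tertiary α-hydroxy aldehyde + Ph3P=C=C=O ⇐ 1,2-diol ⇐ (S)-2-methylglycidol (C4–O stereocentre from the chiral pool) + alkenyl Grignard.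
- Alkenyl bromide ⇐ 2,3-dibromopropene + Ar(CH2)9MgBr ⇐ ArMgBr + 1,9-dibromononane.

Assumptions: plakortolide numbering is used (C1 lactone C=O, C3 the O–O-bearing CH, C4 and C6 the methyl-bearing carbons), and the target SMILES is read as (3R,4R,6S) with H-3, 4-Me and 6-Me cis. The TBS ether of 4-bromophenol and (S)-2-methylglycidol are bought.

**Step 1**
Reactants: 1 (4-bromophenoxy)(tert-butyl)dimethylsilane; 2 1,9-dibromononane
Product: 4 tert-butyl[4-(9-bromononyl)phenoxy]dimethylsilane, via arylmagnesium bromide 3 (not isolated)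
Conditions: Mg, THF, 40 °C; then 2 (3 equiv), Li2CuCl4 (2 mol %), THF, 0 °C → rt
Reagents that add atoms: none
Why: Copper-catalysed (Kochi-type) cross-coupling of an aryl Grignard reagent with a primary alkyl bromide, with excess dibromide suppressing double arylation; no stereocentre is involved.

**Step 2**
Reactants: 4 tert-butyl[4-(9-bromononyl)phenoxy]dimethylsilane; 5 2,3-dibromoprop-1-ene
Product: 7 tert-butyl[4-(11-bromododec-11-en-1-yl)phenoxy]dimethylsilane, via alkylmagnesium bromide 6 (not isolated)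
Conditions: Mg, THF, 40 °C; then 5 (1.2 equiv), CuI (5 mol %), THF, 0 °C → rt
Reagents that add atoms: none
Why: Copper-catalysed allylic substitution of the alkyl Grignard reagent on 2,3-dibromopropene (SN2 and SN2′ give the same 2-bromo-1-alkene); the vinylic bromide is inert.

**Step 3**
Reactants: 7 tert-butyl[4-(11-bromododec-11-en-1-yl)phenoxy]dimethylsilane; 8 (S)-2-methylglycidol [(2S)-(2-methyloxiran-2-yl)methanol]
Product: 11 (2R)-14-{4-[(tert-butyldimethylsilyl)oxy]phenyl}-2-methyl-4-methylidenetetradecane-1,2-diol, via chloromagnesium (S)-2-methylglycidolate 9 (not isolated), via alkenylmagnesium bromide 10 (not isolated)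
Conditions: 8, i-PrMgCl (1.0 equiv), THF, −40 °C; 7, Mg, THF, 50 °C; combine, CuI (10 mol %), −30 → 0 °C; aq NH4Cl
Reagents that add atoms: none
Why: Copper-catalysed Grignard opening of a 2,2-disubstituted epoxide at its unhindered CH2; the quaternary carbinol carbon (C4) is not touched, so its configuration comes intact from the chiral pool (S → R is only a CIP priority change).

**Step 4**
Reactants: 11 (2R)-14-{4-[(tert-butyldimethylsilyl)oxy]phenyl}-2-methyl-4-methylidenetetradecane-1,2-diol
Product: 12 (2R)-14-{4-[(tert-butyldimethylsilyl)oxy]phenyl}-2-hydroxy-2-methyl-4-methylidenetetradecanal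
Conditions: IBX (1.5 equiv), DMSO, rt
Reagents that add atoms: none
Why: IBX oxidation of the primary alcohol to the aldehyde; the tertiary alcohol cannot be oxidised, IBX does not cleave 1,2-diols, and the quaternary α-carbon cannot epimerise.

**Step 5**
Reactants: 12 (2R)-14-{4-[(tert-butyldimethylsilyl)oxy]phenyl}-2-hydroxy-2-methyl-4-methylidenetetradecanal
Product: 14 (5R)-5-(12-{4-[(tert-butyldimethylsilyl)oxy]phenyl}-2-methylidenedodecyl)-5-methylfuran-2(5H)-one, via acyl phosphorus ylide 13 (not isolated)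
Conditions: Ph3P=C=C=O (1.3 equiv), toluene, 80 °C
Reagents that add atoms: ketenylidene(triphenyl)phosphorane (Bestmann ylide), O=C=C=P(c1ccccc1)(c1ccccc1)c1ccccc1
Why: Bestmann butenolide synthesis: the tertiary alcohol adds to the ketene ylide to give an ester-stabilised ylide, which closes the ring by intramolecular Wittig olefination of the aldehyde; C4 is untouched.

**Step 6**
Reactants: 14 (5R)-5-(12-{4-[(tert-butyldimethylsilyl)oxy]phenyl}-2-methylidenedodecyl)-5-methylfuran-2(5H)-one
Product: 15 (5R)-5-[(2S)-12-{4-[(tert-butyldimethylsilyl)oxy]phenyl}-2-hydroperoxy-2-methyldodecyl]-5-methylfuran-2(5H)-one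
Conditions: chiral confined imidodiphosphorimidate (IDPi) Brønsted acid (5 mol %, the enantiomer that gives 6S, found by screening both), anhydrous H2O2 in Et2O (5 equiv), CHCl3/cyclohexane, −20 °C
Reagents that add atoms: hydrogen peroxide, OO
Why: Proposed new method: catalyst-controlled asymmetric Markovnikov perhydration of an unactivated 1,1-dialkyl alkene; the confined acid protonates the terminal CH2 to give the tertiary C6 cation as a contact ion pair inside the chiral pocket, where its three different groups (CH3, linear alkyl, neopentyl-type CH2 carrying the lactone) are told apart, and H2O2 hydrogen-bonded to the counter-anion is delivered to one face to form the C6–O bond as 6S (C4 gives no useful bias, so the diastereoselectivity is catalyst-derived); the closest known reactions are IDPi-catalysed asymmetric intramolecular hydroalkoxylation and hydrolactonization of unactivated 1,1-disubstituted alkenes and the classical mineral-acid-catalysed addition of H2O2 to alkenes giving racemic tertiary hydroperoxides.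

**Step 7**
Reactants: 15 (5R)-5-[(2S)-12-{4-[(tert-butyldimethylsilyl)oxy]phenyl}-2-hydroperoxy-2-methyldodecyl]-5-methylfuran-2(5H)-one
Product: 17 plakortolide S [(3R,4R,6S) in plakortolide numbering; (3S,4aR,7aR)-3-[10-(4-hydroxyphenyl)decyl]-3,4a-dimethyl-tetrahydrofuro[3,2-c][1,2]dioxin-6-one], via O-TBS plakortolide S 16 (not isolated)
Conditions: Et2NH (0.2 equiv), CF3CH2OH, rt; then evaporate; TBAF/AcOH (1:1, 1.5 equiv), THF, 0 °C
Reagents that add atoms: none
Why: Base-catalysed intramolecular 6-exo-trig peroxy-oxa-Michael addition forms the C3–O bond; the tether from C4 can only reach C3 on the face of C5, so the ring fusion is cis and C3 is set as R, and buffered fluoride then cleaves the aryl silyl ether without harming the peroxide or lactone.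

**Compound list**
1 | (4-bromophenoxy)(tert-butyl)dimethylsilane | CC(C)(C)[Si](C)(C)Oc1ccc(Br)cc1 | starting material
2 | 1,9-dibromononane | BrCCCCCCCCCBr | starting material
3 | {4-[(tert-butyldimethylsilyl)oxy]phenyl}magnesium bromide | CC(C)(C)[Si](C)(C)Oc1ccc([Mg]Br)cc1 | intermediate
4 | tert-butyl[4-(9-bromononyl)phenoxy]dimethylsilane | CC(C)(C)[Si](C)(C)Oc1ccc(CCCCCCCCCBr)cc1 | intermediate
5 | 2,3-dibromoprop-1-ene | C=C(Br)CBr | starting material
6 | (9-{4-[(tert-butyldimethylsilyl)oxy]phenyl}nonyl)magnesium bromide | CC(C)(C)[Si](C)(C)Oc1ccc(CCCCCCCCC[Mg]Br)cc1 | intermediate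
7 | tert-butyl[4-(11-bromododec-11-en-1-yl)phenoxy]dimethylsilane | CC(C)(C)[Si](C)(C)Oc1ccc(CCCCCCCCCCC(Br)=C)cc1 | intermediate
8 | (S)-2-methylglycidol | C[C@]1(CO)CO1 | starting material
9 | chloromagnesium (S)-2-methylglycidolate | C[C@]1(CO[Mg]Cl)CO1 | intermediate
10 | (12-{4-[(tert-butyldimethylsilyl)oxy]phenyl}dodec-1-en-2-yl)magnesium bromide | CC(C)(C)[Si](C)(C)Oc1ccc(CCCCCCCCCCC(=C)[Mg]Br)cc1 | intermediate
11 | (2R)-14-{4-[(tert-butyldimethylsilyl)oxy]phenyl}-2-methyl-4-methylidenetetradecane-1,2-diol | C=C(CCCCCCCCCCc1ccc(O[Si](C)(C)C(C)(C)C)cc1)C[C@@](CO)(C)O | intermediate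
12 | (2R)-14-{4-[(tert-butyldimethylsilyl)oxy]phenyl}-2-hydroxy-2-methyl-4-methylidenetetradecanal | C=C(CCCCCCCCCCc1ccc(O[Si](C)(C)C(C)(C)C)cc1)C[C@@](C=O)(C)O | intermediate
13 | (2R)-14-{4-[(tert-butyldimethylsilyl)oxy]phenyl}-2-methyl-4-methylidene-1-oxotetradecan-2-yl (triphenyl-λ5-phosphanylidene)acetate | C=C(CCCCCCCCCCc1ccc(O[Si](C)(C)C(C)(C)C)cc1)C[C@@](C=O)(C)OC(=O)C=P(c1ccccc1)(c1ccccc1)c1ccccc1 | intermediate
14 | (5R)-5-(12-{4-[(tert-butyldimethylsilyl)oxy]phenyl}-2-methylidenedodecyl)-5-methylfuran-2(5H)-one | C=C(CCCCCCCCCCc1ccc(O[Si](C)(C)C(C)(C)C)cc1)C[C@@]1(C)OC(=O)C=C1 | intermediate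
15 | (5R)-5-[(2S)-12-{4-[(tert-butyldimethylsilyl)oxy]phenyl}-2-hydroperoxy-2-methyldodecyl]-5-methylfuran-2(5H)-one | C[C@](OO)(CCCCCCCCCCc1ccc(O[Si](C)(C)C(C)(C)C)cc1)C[C@@]1(C)OC(=O)C=C1 | intermediate
16 | O-TBS plakortolide S (3R,4R,6S) | C[C@]1(CCCCCCCCCCc2ccc(O[Si](C)(C)C(C)(C)C)cc2)C[C@@]2(C)OC(=O)C[C@H]2OO1 | intermediate
17 | plakortolide S (3R,4R,6S) | C[C@]1(CCCCCCCCCCc2ccc(O)cc2)C[C@@]2(C)OC(=O)C[C@H]2OO1 | target

**Total step count:** 7. **Longest linear sequence:** 7 steps (1 → 4 → 7 → 11 → 12 → 14 → 15 → 17).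

**Three steps most likely to fail**

1. Step 6 (the proposed new perhydration). The risks are low catalyst control at C6, re-ionisation of the tertiary hydroperoxide eroding the ratio, alkene isomerisation via the cation, and acid damage to the aryl silyl ether. The fallback sets out from 14 and uses the known Mukaiyama–Isayama hydroperoxysilylation (Co(thd)2 cat., O2, Et3SiH, 1,2-dichloroethane, rt). This radical reaction is selective for the electron-rich 1,1-disubstituted alkene but unselective at C6. It gives the (2S)-triethylsilyl peroxide F1 together with the (2R)-triethylsilyl peroxide F2 in about 1:1 ratio. Brief acidic methanolysis (cat. HCl, MeOH, 0 °C) frees the hydroperoxides, so the fallback comes back to the route at 15, as a mixture with the (2R)-hydroperoxide F3. The mixture is carried through step 7, where F3 passes through O-TBS 6-epi-plakortolide S F4 to 6-epi-plakortolide S F5. F5 is a rigid diastereomer of 17 and is removed by chromatography, at the cost of half the material.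

2. Step 3 (forming the alkenyl Grignard and opening an epoxide that carries a free alkoxide). The risks are Lewis-acid rearrangement of the epoxide or sluggish opening. The fallback sets out from 7 and changes the C4 building block to the ester oxidation level. The same Grignard reagent 10 opens methyl (R)-2-methylglycidate (COC(=O)[C@@]1(C)CO1; CuBr·SMe2 cat., THF, −40 °C) to give the methyl (2R)-2-hydroxy ester F6. Partial reduction with DIBAL-H (2.2 equiv, CH2Cl2, −78 °C) then gives the aldehyde, so the fallback comes back at 12 and bypasses 11 and step 4.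

3. Step 5 (Bestmann annulation on a hindered tertiary alcohol next to a sensitive α-hydroxy aldehyde). The risks are slow O-acylation and α-ketol rearrangement on heating. The fallback sets out from 12 and builds the ring by intermolecular Z-selective olefination followed by lactonisation. Still–Gennari reaction ((CF3CH2O)2P(O)CH2CO2Me, KHMDS, 18-crown-6, THF, −78 °C) gives the methyl (2Z,4R)-4-hydroxy enoate F7. F7 closes to the butenolide on warming with catalytic PPTS, so the fallback comes back at 14.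

**Further compounds**
F1 | step 6 | (5R)-5-[(2S)-12-{4-[(tert-butyldimethylsilyl)oxy]phenyl}-2-methyl-2-(triethylsilylperoxy)dodecyl]-5-methylfuran-2(5H)-one | C[C@](OO[Si](CC)(CC)CC)(CCCCCCCCCCc1ccc(O[Si](C)(C)C(C)(C)C)cc1)C[C@@]1(C)OC(=O)C=C1
F2 | step 6 | (5R)-5-[(2R)-12-{4-[(tert-butyldimethylsilyl)oxy]phenyl}-2-methyl-2-(triethylsilylperoxy)dodecyl]-5-methylfuran-2(5H)-one | C[C@@](OO[Si](CC)(CC)CC)(CCCCCCCCCCc1ccc(O[Si](C)(C)C(C)(C)C)cc1)C[C@@]1(C)OC(=O)C=C1
F3 | step 6 | (5R)-5-[(2R)-12-{4-[(tert-butyldimethylsilyl)oxy]phenyl}-2-hydroperoxy-2-methyldodecyl]-5-methylfuran-2(5H)-one | C[C@@](OO)(CCCCCCCCCCc1ccc(O[Si](C)(C)C(C)(C)C)cc1)C[C@@]1(C)OC(=O)C=C1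
F4 | step 6 | O-TBS 6-epi-plakortolide S (3R,4R,6R) | C[C@@]1(CCCCCCCCCCc2ccc(O[Si](C)(C)C(C)(C)C)cc2)C[C@@]2(C)OC(=O)C[C@H]2OO1
F5 | step 6 | 6-epi-plakortolide S (3R,4R,6R) | C[C@@]1(CCCCCCCCCCc2ccc(O)cc2)C[C@@]2(C)OC(=O)C[C@H]2OO1
F6 | step 3 | methyl (2R)-14-{4-[(tert-butyldimethylsilyl)oxy]phenyl}-2-hydroxy-2-methyl-4-methylidenetetradecanoate | C=C(CCCCCCCCCCc1ccc(O[Si](C)(C)C(C)(C)C)cc1)C[C@@](C(=O)OC)(C)O
F7 | step 5 | methyl (2Z,4R)-16-{4-[(tert-butyldimethylsilyl)oxy]phenyl}-4-hydroxy-4-methyl-6-methylidenehexadec-2-enoate | C=C(CCCCCCCCCCc1ccc(O[Si](C)(C)C(C)(C)C)cc1)C[C@@](/C=C\C(=O)OC)(C)O
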